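1. Slowness is the clue. At 20.0 min the south-east run holds 8.2% of X, against 22.3% in the east run. D and G are equal in these runs, and Q differs.

the same everywhere: D 0.020 M

| run | G | Q | remark | time |
|---|---|---|---|---|
| east | 0.5 mol% | 34 µM | run made earlier |  |
| south-east | 0.5 mol% | 75 µM | run made earlier |  |
| north-east | 0.25 mol% | 50 µM | run made earlier |  |
| flask | 0.5 mol% | 50 µM |  | 15 min |

| run | time / min | X / % |
|---|---|---|
| east | 2.50 | 1.0 |
| east | 5.00 | 2.8 |
| east | 8.00 | 7.4 |
| east | 10.0 | 9.5 |
| east | 12.0 | 11.2 |
| east | 15.0 | 17.3 |
| east | 20.0 | 22.3 |
| south-east | 1.00 | 0.3 |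
| south-east | 3.00 | 1.6 |
| south-east | 5.00 | 0.6 |
| south-east | 8.00 | 1.6 |
| south-east | 10.0 | 6.2 |
| south-east | 15.0 | 6.0 |
| south-east | 20.0 | 8.2 |
| north-east | 1.50 | 0 |
| north-east | 5.00 | 0.4 |
| north-east | 8.00 | 0.8 |
| north-east | 12.0 | 2.8 |
| north-east | 20.0 | 2.5 |

(scatter of a reading: 1 percentage point)

- given per volume of solution although it is solid: D
- the numbers in the tables scatter by 1 percentage point (one standard deviation)
- at the start none of D is in solution

1. X at 15 min, in percent of the D charged
2. the change that raises the amount of X at 15 min, in percent of the D charged most ("none" if none brings more than 2 percentage points) (ochre / amber / green / none)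
3. amount of X at 15 min, in percent of the D charged, after green

- ochre: doubling the solubility of D, all else as stated
- amber: doubling the amount of G, all else as stated
- green: doubling the dissolution coefficient of D, all else as stated

2. I divide the two readings at that same time, so time drops out: the ratio reads 2.72.

3. I suspect Q acts as a catalyst poison, taking G one for one. Both runs charge cG = 100 µM. So cG minus cQ is 66.0 µM in the east run and 25.0 µM in the south-east run, a ratio of 2.64, close to the ratio of the readings.

4. A separate check is the north-east run. There cG is 50.0 µM, equal to cQ, and X reads 2.5% at 20.0 min.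

5. My rule, with cD held at 0.020 M: at a given time, X scales with free G, the G charged minus the Q charged. In this flask free G is 50.0 µM.

6. Scaling the east reading at 15.0 min gives 13.1%. That rests on one reading, which scatters by 1 percentage point. So I reforge it with the mean of the east readings at 10.0 min and 20.0 min, which is 15.9%. Scaled, that gives 12.0%, and I commit to this.

7. Amber raises free G to 150 µM, 3.00 times the flask's value, so I choose amber. I read the slow start of the east run, 1.0% at 2.50 min, as D dissolving, so I expect green to shorten that start, and I rank it below amber.

8. The forecast gives 12%, amber and 13% after green, on the ground that “Q therefore titrates G almost stoichiometrically”.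

    J → G + X (k = 0.301 /s)
    G + Q → L (k = 433 /M/s)
    Z + G → J (k = 9.23 /M/s)
    D ⇌ Z, rate k4*(cs4 - [Z]) while solid is left; crystals form when [Z] > cs4 (solubility = 12.0 mM, k = 0.00291 /s)

The flask gives 12.0%. The largest gain is amber, at 20 points, against 7.4 points for ochre and 2.8 points for green, and green ends at 14.9%. At 15.0 min the flask holds 50.0% of the catalyst as L, the off-cycle form, with 0% of Q left, while G and J together hold 50.0%. A neighbour flask has cQ = 12.0 µM, so free G is 88.0 µM against 50.0 µM. Scaling 12.0% by that ratio gives 21.1%, and the neighbour flask gives 20.2%.

The numbers in the tables are simulated with constants of no real substance.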